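**Plan**
- Retrosynthesis: cut C12–C13 (side chain), then C5–C10 and C8–C9 of ring B in one [4+2], then C1–C10, C7–C8 and C3–C4 of the open chain.
- Enabling feature: ring B (C5–C10) carries oxygen on C6 between C5 and C7, and carbon C11 on C9 beside the quaternary C10. This is a 2-oxy diene C5=C6–C7=C8 facing an enoyl dienophile C9=C10 (C11 carbonyl), with C1–C4 of ring A as the tether.
- Forward: an acyclic triene is assembled from mesityl oxide, allyltrimethylsilane, acetaldehyde and an (E)-3-triflyloxybutenoyl oxazolidinone; one intramolecular Diels–Alder reaction closes rings A and B together.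
- Ring B is then oxidised (7-en-6-one, 7,8-epoxide, 8-OH, 6-OH), C11 becomes a vinyl group, and C13–C16 is joined last by a B-alkyl Suzuki–Miyaura coupling.
- Stereochemistry: C9 and C10 from the (R)-4-benzyloxazolidinone and the E dienophile; C5 from the endo transition state; C8 from face-selective epoxidation; C6 from thermodynamic reduction; both E enoates from E enol triflates.

Key step: step 9

Remark: labdane numbering is used for all ring compounds (C20 on C10, C17 on C8, C18/C19 on C4, C11 on C9); the target is taken as the ent-labdane with C20, C11 and C17 on one face and H5, 6-OH and 8-OH (both equatorial) on the other.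

**Route**

Step 1
Reactants: 1 4-methylpent-3-en-2-one (mesityl oxide); 2 allyltrimethylsilane
Product: 3 4,4-dimethylhept-6-en-2-one
Conditions: TiCl4 (1.0 equiv), CH2Cl2, −78 °C; then H2O
Reagents that add atoms: none
Why: Hosomi–Sakurai conjugate allylation: the TiCl4-activated β,β-dimethyl enone is attacked at its β-carbon (C4) by the allylsilane, which builds the quaternary gem-dimethyl carbon and the C1–C3 unit without creating a stereocentre.

Step 2
Reactants: 3 4,4-dimethylhept-6-en-2-one; 4 acetaldehyde
Product: 6 2-hydroxy-6,6-dimethylnon-8-en-4-one (racemic), via lithium enolate 5 (not isolated)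
Conditions: LiN(i-Pr)2, THF, −78 °C; then MeCHO, −78 °C; aq. NH4Cl
Reagents that add atoms: none
Why: Kinetic deprotonation takes the methyl group in preference to the neopentyl CH2 and the lithium enolate adds to acetaldehyde (aldol addition); the carbinol centre forms as a racemate and is removed in the next step.

Step 3
Reactants: 6 2-hydroxy-6,6-dimethylnon-8-en-4-one
Product: 8 (2E)-6,6-dimethylnona-2,8-dien-4-one, via mesylate 7 (not isolated)
Conditions: MsCl, Et3N (excess), CH2Cl2, 0 °C → rt
Reagents that add atoms: none
Why: Mesylation followed by E1cB elimination completes the aldol condensation and should give the conjugated enone as the thermodynamically favoured E isomer.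

Step 4
Reactants: 8 (2E)-6,6-dimethylnona-2,8-dien-4-one
Product: 9 tert-butyl{[(2E,4Z)-6,6-dimethylnona-2,4,8-trien-4-yl]oxy}dimethylsilane
Conditions: TBSOTf, Et3N, CH2Cl2, −78 → 0 °C
Reagents that add atoms: tert-butyldimethylsilyl trifluoromethanesulfonate, CC(C)(C)[Si](C)(C)OS(=O)(=O)C(F)(F)F
Why: Soft enolisation (silyl triflate/amine): the O-silylated enone should lose the α' proton at C5 because the γ protons of the E-propenyl group are less acidic and poorly placed, and the Z silyl dienol ether should form because the quaternary carbon avoids allylic 1,3-strain with the propenyl group, which puts the future tether on the outside of the diene.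

Step 5
Reactants: 10 tert-butyl 3-oxobutanoate
Product: 11 tert-butyl (2E)-3-{[(trifluoromethyl)sulfonyl]oxy}but-2-enoate
Conditions: Tf2O, aq. Me4NOH, hexanes, 5 °C
Reagents that add atoms: trifluoromethanesulfonic anhydride, O=S(=O)(OS(=O)(=O)C(F)(F)F)C(F)(F)F
Why: O-Triflation of the β-keto ester enolate: with the non-chelating tetramethylammonium counter-ion the enolate reacts in its extended form and should give the E enol triflate (triflate trans to the ester), the geometry that later places the alkyl chain trans to the carbonyl.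

Step 6
Reactants: 11 tert-butyl (2E)-3-{[(trifluoromethyl)sulfonyl]oxy}but-2-enoate
Product: 12 (2E)-3-{[(trifluoromethyl)sulfonyl]oxy}but-2-enoic acid
Conditions: CF3CO2H, CH2Cl2, rt
Reagents that add atoms: none
Why: Acidolysis of the tert-butyl ester with loss of 2-methylpropene; the vinyl triflate is inert to trifluoroacetic acid and the alkene geometry is not touched.

Step 7
Reactants: 12 (2E)-3-{[(trifluoromethyl)sulfonyl]oxy}but-2-enoic acid; 13 (R)-4-benzyloxazolidin-2-one
Product: 16 (R)-4-benzyl-3-[(2E)-3-{[(trifluoromethyl)sulfonyl]oxy}but-2-enoyl]oxazolidin-2-one, via acid chloride 14 (not isolated), via lithium oxazolidinide 15 (not isolated)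
Conditions: 12, (COCl)2, DMF (cat.), CH2Cl2, 0 °C → rt, evaporate; separately 13, n-BuLi, THF, −78 °C; combine at −78 °C
Reagents that add atoms: none
Why: N-Acylation of the lithiated oxazolidinone by the acid chloride at −78 °C, where acyl substitution is much faster than addition–elimination at the triflate-bearing carbon; the auxiliary stereocentre and the E geometry are carried through unchanged.

Step 8
Reactants: 9 tert-butyl{[(2E,4Z)-6,6-dimethylnona-2,4,8-trien-4-yl]oxy}dimethylsilane; 16 (R)-4-benzyl-3-[(2E)-3-{[(trifluoromethyl)sulfonyl]oxy}but-2-enoyl]oxazolidin-2-one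
Product: 18 (R)-4-benzyl-3-[(2E,8Z,10E)-9-(tert-butyldimethylsilyloxy)-3,7,7-trimethyldodeca-2,8,10-trienoyl]oxazolidin-2-one, via B-alkyl-9-BBN 17 (not isolated)
Conditions: 9-BBN (1.1 equiv), THF, 0 °C → rt; then 16, PdCl2(dppf) (5 mol %), K3PO4, DMF–THF, 50 °C
Reagents that add atoms: none
Why: 9-BBN hydroborates the monosubstituted alkene (anti-Markovnikov) far faster than the conjugated diene or the trisubstituted enol ether, and the B-alkyl Suzuki–Miyaura coupling with the vinyl triflate proceeds with retention under anhydrous phosphate, so the 2E enoyl imide should form while the silyl dienol ether and the imide survive.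

Step 9
Reactants: 18 (R)-4-benzyl-3-[(2E,8Z,10E)-9-(tert-butyldimethylsilyloxy)-3,7,7-trimethyldodeca-2,8,10-trienoyl]oxazolidin-2-one
Product: 19 (R)-4-benzyl-3-[6-(tert-butyldimethylsilyloxy)-12,13,14,15,16-pentanor-ent-labd-6-en-11-oyl]oxazolidin-2-one (trans-decalin silyl enol ether; C11 acyl group, C17 and C20 methyls mutually cis, H5 trans to C20)
Conditions: Me2AlCl (1.5 equiv), CH2Cl2, −78 → −20 °C; aq. NaHCO3/Rochelle salt
Reagents that add atoms: none
Why: With more than one equivalent of Me2AlCl the imide becomes the cationic bidentate chelate [Me2Al(imide)]+ Me2AlCl2−, which locks the enoyl group s-cis and makes C10 strongly electrophilic, so the nucleophilic enol ether carbon C5 bonds to C10 ahead of C8–C9 in a concerted but asynchronous [4+2]. The closest known reaction type is the dialkylaluminium chloride-promoted intramolecular Diels–Alder reaction of triene N-acyloxazolidinones, together with the known additions of 2-silyloxy dienes to hindered Lewis-acid-activated dienophiles. Ring B closes by the cycloaddition itself (C5–C10 and C8–C9, six-membered carbocycle), and ring A closes through the four-carbon tether C1–C4 that links the diene terminus C5 to the dienophile carbon C10 (type 1 intramolecular mode, fused six-membered ring). C10 and C9 take their absolute configuration from the (R)-benzyl group, which shields one face of the chelated dienophile, and their cis relationship (C20/C11) from the E dienophile; C5 (trans ring fusion) and C8 (C17 cis to C11) follow from the carbonyl-endo transition state with the tether on the outside position of the diene. The step needs facial and endo selectivity, secured by the rigid chelate and the auxiliary, and an s-cis diene with the tether outside, secured by the Z silyl dienol ether; the gem-dimethyl group at C4 should help the chain fold.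

Step 10
Reactants: 19 cycloadduct imide
Product: 20 6-(tert-butyldimethylsilyloxy)-12,13,14,15,16-pentanor-ent-labd-6-en-11-ol (ring configuration as in 19)
Conditions: LiBH4, MeOH (1 equiv), THF, 0 °C → rt
Reagents that add atoms: none
Why: Reductive cleavage of the N-acyloxazolidinone: hydride attacks the exocyclic carbonyl, the auxiliary is released for recovery, the silyl enol ether is inert to borohydride and no stereocentre is affected.

Step 11
Reactants: 20 silyl enol ether alcohol
Product: 21 11-hydroxy-12,13,14,15,16-pentanor-ent-labd-7-en-6-one (trans ring fusion; C11 cis to C20)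
Conditions: Pd(OAc)2 (1.1 equiv), MeCN, rt → 40 °C
Reagents that add atoms: none
Why: Saegusa–Ito oxidation: the silyl enol ether gives a palladium enolate at C7 whose only β-hydrogen is H8, so the 7-en-6-one should form regiospecifically and the provisional C8 stereocentre is erased on purpose.

Step 12
Reactants: 21 11-hydroxy-7-en-6-one
Product: 22 7,8-epoxy-11-hydroxy-12,13,14,15,16-pentanor-ent-labdan-6-one (epoxide oxygen on the H5 face, C17 on the C20 face)
Conditions: 30% H2O2, NaOH (0.3 equiv), MeOH, 0 °C → rt
Reagents that add atoms: hydrogen peroxide, OO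
Why: Weitz–Scheffer nucleophilic epoxidation: hydroperoxide adds to C8 of the enone from the face opposite the axial C20 methyl and the C9 substituent, so the oxygen should end up on the H5 face with C17 axial, which sets C8.

Step 13
Reactants: 22 epoxy ketone
Product: 23 8,11-dihydroxy-12,13,14,15,16-pentanor-ent-labdan-6-one (8-OH equatorial, cis to H5; C17 axial, cis to C20)
Conditions: SmI2 (2.2 equiv), THF–MeOH, −78 °C
Reagents that add atoms: none
Why: Two-electron reduction of the α,β-epoxy ketone by SmI2 cleaves only the C7–O bond next to the carbonyl and methanol protonates the samarium enolate, so the C8–O bond and its configuration stay untouched.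

Step 14
Reactants: 23 β-hydroxy ketone
Product: 24 12,13,14,15,16-pentanor-ent-labdane-6,8,11-triol (6-OH and 8-OH equatorial, both cis to H5)
Conditions: Li, liquid NH3–THF, EtOH, −78 → −33 °C
Reagents that add atoms: none
Why: Dissolving-metal reduction of the ketone runs under thermodynamic control and should give the equatorial C6 alcohol, because the axial epimer (the one expected from hydride reagents attacking the open face) would be syn-diaxial to C20 and to the axial C4 methyl group.

Step 15
Reactants: 24 triol
Product: 25 6,8-dihydroxy-12,13,14,15,16-pentanor-ent-labdan-11-al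
Conditions: TEMPO (10 mol %), PhI(OAc)2, CH2Cl2, rt
Reagents that add atoms: none
Why: Oxoammonium (TEMPO/PhI(OAc)2) oxidation is selective for the primary alcohol over the hindered secondary and the tertiary hydroxyl and stops at the aldehyde under near-neutral conditions that should not epimerise C9.

Step 16
Reactants: 25 dihydroxy aldehyde
Product: 26 13,14,15,16-tetranor-ent-labd-11-ene-6,8-diol (C9 vinyl group; ring configuration as in 24)
Conditions: Ph3PCH3Br, KN(SiMe3)2, THF, 0 °C; then 25, −78 → 0 °C (excess ylide)
Reagents that add atoms: methyltriphenylphosphonium bromide, C[P+](c1ccccc1)(c1ccccc1)c1ccccc1.[Br-]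
Why: Wittig methylenation with excess ylide at low temperature, where addition to the aldehyde should be faster than retro-aldol cleavage or enolisation, turns C11 into the vinyl group without touching C9.

Step 17
Reactants: 27 methyl 3-oxobutanoate
Product: 28 methyl (2E)-3-{[(trifluoromethyl)sulfonyl]oxy}but-2-enoate
Conditions: Tf2O, aq. Me4NOH, hexanes, 5 °C
Reagents that add atoms: trifluoromethanesulfonic anhydride, O=S(=O)(OS(=O)(=O)C(F)(F)F)C(F)(F)F
Why: O-Triflation of the non-chelated tetramethylammonium enolate of the β-keto ester, as in step 5, should give the E enol triflate needed for the 13E side chain.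

Step 18
Reactants: 26 vinyl diol; 28 methyl (2E)-3-{[(trifluoromethyl)sulfonyl]oxy}but-2-enoate
Product: 30 methyl (2E)-5-[(1S,2S,4R,4aR,8aR)-2,4-dihydroxy-2,5,5,8a-tetramethyldecahydronaphthalen-1-yl]-3-methylpent-2-enoate (target; methyl (13E)-6,8-dihydroxy-ent-labd-13-en-15-oate), via alkylborane 29 (not isolated)
Conditions: 9-BBN (excess), THF, rt → 50 °C; then aq. K3PO4, 28, PdCl2(dppf) (5 mol %), DMF, rt → 40 °C
Reagents that add atoms: none
Why: 9-BBN hydroborates the vinyl group at its terminal carbon (the excess is taken up by the two hydroxyls as borinates that hydrolyse on work-up), and B-alkyl Suzuki–Miyaura coupling with the E enol triflate proceeds with retention, so the 13E enoate should form directly without protecting groups.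

**Compound list**

1 | 4-methylpent-3-en-2-one (mesityl oxide) | CC(=O)C=C(C)C | starting material
2 | allyltrimethylsilane | C=CC[Si](C)(C)C | starting material
3 | 4,4-dimethylhept-6-en-2-one | CC(=O)CC(C)(C)CC=C | intermediate
4 | acetaldehyde | CC=O | starting material
5 | lithium 4,4-dimethylhepta-1,6-dien-2-olate (kinetic enolate of 3, not isolated) | [Li+].[O-]C(=C)CC(C)(C)CC=C | intermediate
6 | 2-hydroxy-6,6-dimethylnon-8-en-4-one (racemic) | CC(O)CC(=O)CC(C)(C)CC=C | intermediate
7 | 6,6-dimethyl-4-oxonon-8-en-2-yl methanesulfonate (racemic, not isolated) | CC(OS(C)(=O)=O)CC(=O)CC(C)(C)CC=C | intermediate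
8 | (2E)-6,6-dimethylnona-2,8-dien-4-one | C/C=C/C(=O)CC(C)(C)CC=C | intermediate
9 | tert-butyl{[(2E,4Z)-6,6-dimethylnona-2,4,8-trien-4-yl]oxy}dimethylsilane | C/C=C/C(O[Si](C)(C)C(C)(C)C)=C/C(C)(C)CC=C | intermediate
10 | tert-butyl 3-oxobutanoate | CC(=O)CC(=O)OC(C)(C)C | starting material
11 | tert-butyl (2E)-3-{[(trifluoromethyl)sulfonyl]oxy}but-2-enoate | C/C(OS(=O)(=O)C(F)(F)F)=C\C(=O)OC(C)(C)C | intermediate
12 | (2E)-3-{[(trifluoromethyl)sulfonyl]oxy}but-2-enoic acid | C/C(OS(=O)(=O)C(F)(F)F)=C\C(=O)O | intermediate
13 | (R)-4-benzyloxazolidin-2-one | O=C1N[C@H](Cc2ccccc2)CO1 | starting material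
14 | (2E)-3-{[(trifluoromethyl)sulfonyl]oxy}but-2-enoyl chloride (not isolated) | C/C(OS(=O)(=O)C(F)(F)F)=C\C(Cl)=O | intermediate
15 | lithium salt of (R)-4-benzyloxazolidin-2-one (not isolated) | [Li+].O=C1[N-][C@H](Cc2ccccc2)CO1 | intermediate
16 | (R)-4-benzyl-3-[(2E)-3-{[(trifluoromethyl)sulfonyl]oxy}but-2-enoyl]oxazolidin-2-one | C/C(OS(=O)(=O)C(F)(F)F)=C\C(=O)N1C(=O)OC[C@H]1Cc1ccccc1 | intermediate
17 | 9-[(5Z,7E)-6-(tert-butyldimethylsilyloxy)-4,4-dimethylnona-5,7-dien-1-yl]-9-borabicyclo[3.3.1]nonane (not isolated) | C/C=C/C(O[Si](C)(C)C(C)(C)C)=C/C(C)(C)CCCB1C2CCCC1CCC2 | intermediate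
18 | (R)-4-benzyl-3-[(2E,8Z,10E)-9-(tert-butyldimethylsilyloxy)-3,7,7-trimethyldodeca-2,8,10-trienoyl]oxazolidin-2-one | C/C=C/C(O[Si](C)(C)C(C)(C)C)=C/C(C)(C)CCC/C(C)=C/C(=O)N1C(=O)OC[C@H]1Cc2ccccc2 | intermediate
19 | (R)-4-benzyl-3-[6-(tert-butyldimethylsilyloxy)-12,13,14,15,16-pentanor-ent-labd-6-en-11-oyl]oxazolidin-2-one (trans-decalin; C11, C17, C20 cis; H5 trans to C20) | O=C([C@H]1[C@]2(C)CCCC(C)(C)[C@H]2C(O[Si](C)(C)C(C)(C)C)=C[C@H]1C)N3C(=O)OC[C@H]3Cc4ccccc4 | intermediate
20 | 6-(tert-butyldimethylsilyloxy)-12,13,14,15,16-pentanor-ent-labd-6-en-11-ol | OC[C@H]1[C@]2(C)CCCC(C)(C)[C@H]2C(O[Si](C)(C)C(C)(C)C)=C[C@H]1C | intermediate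
21 | 11-hydroxy-12,13,14,15,16-pentanor-ent-labd-7-en-6-one | OC[C@H]1[C@]2(C)CCCC(C)(C)[C@H]2C(=O)C=C1C | intermediate
22 | 7,8-epoxy-11-hydroxy-12,13,14,15,16-pentanor-ent-labdan-6-one (epoxide on the H5 face) | OC[C@H]1[C@]2(C)CCCC(C)(C)[C@H]2C(=O)[C@@H]3O[C@@]31C | intermediate
23 | 8,11-dihydroxy-12,13,14,15,16-pentanor-ent-labdan-6-one (8-OH equatorial, cis to H5) | OC[C@H]1[C@]2(C)CCCC(C)(C)[C@H]2C(=O)C[C@]1(C)O | intermediate
24 | 12,13,14,15,16-pentanor-ent-labdane-6,8,11-triol (6-OH and 8-OH equatorial, cis to H5) | OC[C@H]1[C@]2(C)CCCC(C)(C)[C@H]2[C@H](O)C[C@]1(C)O | intermediate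
25 | 6,8-dihydroxy-12,13,14,15,16-pentanor-ent-labdan-11-al | O=C[C@H]1[C@]2(C)CCCC(C)(C)[C@H]2[C@H](O)C[C@]1(C)O | intermediate
26 | 13,14,15,16-tetranor-ent-labd-11-ene-6,8-diol | C=C[C@H]1[C@]2(C)CCCC(C)(C)[C@H]2[C@H](O)C[C@]1(C)O | intermediate
27 | methyl 3-oxobutanoate | CC(=O)CC(=O)OC | starting material
28 | methyl (2E)-3-{[(trifluoromethyl)sulfonyl]oxy}but-2-enoate | C/C(OS(=O)(=O)C(F)(F)F)=C\C(=O)OC | intermediate
29 | 12-(9-borabicyclo[3.3.1]nonan-9-yl)-13,14,15,16-tetranor-ent-labdane-6,8-diol (not isolated; hydroxyls transiently O-borylated) | C1CCC2CCCC1B2CC[C@H]3[C@]4(C)CCCC(C)(C)[C@H]4[C@H](O)C[C@]3(C)O | intermediate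
30 | methyl (2E)-5-[(1S,2S,4R,4aR,8aR)-2,4-dihydroxy-2,5,5,8a-tetramethyldecahydronaphthalen-1-yl]-3-methylpent-2-enoate | COC(=O)/C=C(\C)CC[C@H]1[C@]2(C)CCCC(C)(C)[C@H]2[C@H](O)C[C@]1(C)O | target

**Step count and risks**

Total step count: 18. Longest linear sequence: 14 steps (steps 1–4, 8–16 and 18).

Steps most likely to fail:

1. Step 9. The C5–C10 bond joins a neopentyl carbon to a carbon that becomes quaternary. The cycloaddition may therefore be too slow, so that the Lewis acid strips the silyl group from the dienol ether first, or it may lose endo and facial control. Fallback (stepwise anionic double Michael reaction that forms the same two bonds): setting out from 18, mild acid hydrolysis (AcOH, THF–H2O) of the silyl dienol ether would give (R)-4-benzyl-3-[(2E,10E)-3,7,7-trimethyl-9-oxododeca-2,10-dienoyl]oxazolidin-2-one F1. Kinetic deprotonation of F1 at C5 with LiN(SiMe3)2 in THF at −78 °C should trigger Michael addition of C5 to C10, then addition of the resulting imide enolate (C9) to C8. Trapping the C6 enolate with TBSCl returns the route to 19.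

2. Step 8. The basic coupling medium may cleave the silyl dienol ether or attack the triflyloxy enoyl imide before transmetalation, or the borane may not discriminate fully between the terminal alkene and the diene. Fallback (robust ester partner, auxiliary attached afterwards): setting out from 9 through the same alkylborane 17, coupling with the ester triflate 28 (PdCl2(dppf), K3PO4) would give methyl (2E,8Z,10E)-9-[(tert-butyldimethylsilyl)oxy]-3,7,7-trimethyldodeca-2,8,10-trienoate F2. Anhydrous ester cleavage with KOSiMe3 in THF and buffering to pH 5 would give (2E,8Z,10E)-9-[(tert-butyldimethylsilyl)oxy]-3,7,7-trimethyldodeca-2,8,10-trienoic acid F3. Activation with PivCl/Et3N would give the mixed pivalic anhydride F4, which acylates the lithium oxazolidinide 15 and comes back to the route at 18.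

3. Step 16. Under the basic ylide the free β-hydroxy aldehyde may undergo retro-aldol opening of ring B (C8–C9), dehydration, or epimerisation at C9 faster than olefination. Fallback (temporary silyl protection so that no free β-hydroxy aldehyde is formed): setting out from 24, TESOTf/2,6-lutidine would give 6,8,11-tris(triethylsilyloxy)-12,13,14,15,16-pentanor-ent-labdane F5. Swern conditions ((COCl)2, DMSO, Et3N, −78 → −30 °C) cleave and oxidise only the primary triethylsilyl ether, giving 6,8-bis(triethylsilyloxy)-12,13,14,15,16-pentanor-ent-labdan-11-al F6. Wittig methylenation (Ph3PCH3Br, KN(SiMe3)2) would give 6,8-bis(triethylsilyloxy)-13,14,15,16-tetranor-ent-labd-11-ene F7, and n-Bu4NF in THF removes both silyl groups and returns to the route at 26.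

**Further compounds**

F1 | step 9 | (R)-4-benzyl-3-[(2E,10E)-3,7,7-trimethyl-9-oxododeca-2,10-dienoyl]oxazolidin-2-one | C/C=C/C(=O)CC(C)(C)CCC/C(C)=C/C(=O)N1C(=O)OC[C@H]1Cc1ccccc1
F2 | step 8 | methyl (2E,8Z,10E)-9-[(tert-butyldimethylsilyl)oxy]-3,7,7-trimethyldodeca-2,8,10-trienoate | C/C=C/C(O[Si](C)(C)C(C)(C)C)=C/C(C)(C)CCC/C(C)=C/C(=O)OC
F3 | step 8 | (2E,8Z,10E)-9-[(tert-butyldimethylsilyl)oxy]-3,7,7-trimethyldodeca-2,8,10-trienoic acid | C/C=C/C(O[Si](C)(C)C(C)(C)C)=C/C(C)(C)CCC/C(C)=C/C(=O)O
F4 | step 8 | (2E,8Z,10E)-9-[(tert-butyldimethylsilyl)oxy]-3,7,7-trimethyldodeca-2,8,10-trienoic 2,2-dimethylpropanoic anhydride | C/C=C/C(O[Si](C)(C)C(C)(C)C)=C/C(C)(C)CCC/C(C)=C/C(=O)OC(=O)C(C)(C)C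
F5 | step 16 | 6,8,11-tris(triethylsilyloxy)-12,13,14,15,16-pentanor-ent-labdane | CC[Si](CC)(CC)OC[C@H]1[C@]2(C)CCCC(C)(C)[C@H]2[C@H](O[Si](CC)(CC)CC)C[C@]1(C)O[Si](CC)(CC)CC
F6 | step 16 | 6,8-bis(triethylsilyloxy)-12,13,14,15,16-pentanor-ent-labdan-11-al | O=C[C@H]1[C@]2(C)CCCC(C)(C)[C@H]2[C@H](O[Si](CC)(CC)CC)C[C@]1(C)O[Si](CC)(CC)CC
F7 | step 16 | 6,8-bis(triethylsilyloxy)-13,14,15,16-tetranor-ent-labd-11-ene | C=C[C@H]1[C@]2(C)CCCC(C)(C)[C@H]2[C@H](O[Si](CC)(CC)CC)C[C@]1(C)O[Si](CC)(CC)CC
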